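**Retrosynthetic overview**

- The strategy rests on the seven-membered ring (C1, C5, C6, C7, C8, C9, C10). Its C6 and C9 oxygens lie 1,4 to each other across C7=C8(Me), so at the ketone level the ring is a cyclohept-2-ene-1,4-dione, i.e. a dehydro-1,4-diketone.
- Ester C–O and the two carbinol C–H bonds are disconnected first (C9 ketone reduction, vanilloylation, OH-directed C6 reduction), then C7=C8 (dehydrogenation), leaving the saturated bicyclic 6,9-diketone.
- Key disconnection C8–C9: carbene-catalysed umpolung addition of a C9 aldehyde to C8 of a crotonyl ketone on a trans-1,2-disubstituted cyclopentane.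
- The cyclopentane comes from 3-allylcyclopentenone: asymmetric conjugate methylation (C1), aldol with crotonaldehyde (C5–C6), isopropylcerium addition (C4), oxidation, silylation, ozonolysis.
- Ring order: the five-membered ring is bought; the seven-membered ring is closed in step 8.

Key step: step 8

Remark: daucane numbering is used for all intermediates (C1 quaternary C–Me, C2/C3 ring CH2, C4 carbinol carbon bearing iPr, C5 ring-fusion CH, C6–C10 the other seven-ring carbons; C10/C9 are the two carbons of the arm on C1). β is the face of the C1 methyl. The target SMILES corresponds to 1β-Me, 4β-OH, 4α-iPr, 5α-H (trans fusion), 6α-vanilloyloxy, 9β-OH.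

**Route**

Step 1
Reactants: 1 3-ethoxycyclopent-2-en-1-one; 2 allylmagnesium bromide
Product: 4 3-allylcyclopent-2-en-1-one, via bromomagnesium alkoxide 3 (not isolated)
Conditions: THF, 0 °C; then 1 M HCl, 0 °C, 15 min
Reagents that add atoms: none
Why: Stork–Danheiser sequence, in which 1,2-addition of the Grignard reagent to the vinylogous ester is followed by acid-induced loss of ethanol with carbonyl transposition, the short cold acid treatment keeping the allyl double bond out of conjugation.

Step 2
Reactants: 4 3-allylcyclopent-2-en-1-one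
Product: 6 (R)-[(3-allyl-3-methylcyclopent-1-en-1-yl)oxy]trimethylsilane, via dimethylaluminium enolate 5 (not isolated)
Conditions: Me3Al, Cu(OTf)2 (5 mol %), chiral bidentate NHC–Ag complex (2.5 mol %), THF, −78 °C; then TMSOTf, −78 → 0 °C
Reagents that add atoms: trimethylaluminium C[Al](C)C; trimethylsilyl triflate C[Si](C)(C)OS(=O)(=O)C(F)(F)F
Why: Copper-catalysed asymmetric conjugate addition of Me3Al to a β-substituted cyclopentenone sets the C1 quaternary centre under ligand control (the ligand antipode that gives the R centre is used), and O-silylation fixes the regiodefined C4–C5 enolate.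

Step 3
Reactants: 6 (R)-[(3-allyl-3-methylcyclopent-1-en-1-yl)oxy]trimethylsilane; 7 (E)-crotonaldehyde
Product: 9 (2S,3R)-3-allyl-2-[(E)-1-hydroxybut-2-en-1-yl]-3-methylcyclopentan-1-one (side chain cis to the ring methyl; both C6 carbinol epimers), via lithium enolate 8 (not isolated)
Conditions: MeLi, THF, 0 °C; then 7, −78 °C; AcOH/THF quench at −78 °C
Reagents that add atoms: none
Why: MeLi cleaves the silyl enol ether to the regiodefined lithium enolate, which undergoes aldol (1,2-) addition to the enal at −78 °C; the aldehyde should approach C5 anti to the larger allyl group on C1, placing the C6 chain cis to the methyl, with a moderate preference so that the minor C5 epimer is removed by chromatography, while the C6 carbinol configuration is irrelevant because it is oxidised in step 5.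

Step 4
Reactants: 9 aldol adduct
Product: 10 3-allyl-2-[(E)-1-hydroxybut-2-en-1-yl]-1-isopropyl-3-methylcyclopentan-1-ol (4β-OH cis to the C5 side chain and the C1 methyl; 4α-iPr)
Conditions: i-PrMgCl (3.5 equiv), anhydrous CeCl3 (3.5 equiv), THF, −78 → −40 °C; aq. NH4Cl
Reagents that add atoms: isopropylmagnesium chloride CC(C)[Mg]Cl
Why: Organocerium 1,2-addition, which suppresses enolisation and β-hydride reduction of the hindered ketone, should occur on the cyclopentanone face anti to the adjacent branched C5 substituent after the first equivalent has formed the C6 alkoxide, giving 4α-isopropyl and 4β-hydroxyl.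

Step 5
Reactants: 10 diol
Product: 11 (E)-1-[5-allyl-2-hydroxy-2-isopropyl-5-methylcyclopentyl]but-2-en-1-one (acyl β; OH β; iPr α; allyl α)
Conditions: Dess–Martin periodinane, NaHCO3, CH2Cl2, 0 °C → rt
Reagents that add atoms: none
Why: Dess–Martin oxidation converts the secondary allylic alcohol into the (E)-enone under buffered neutral conditions that spare the tertiary alcohol and avoid retro-aldol cleavage, and both C6 epimers converge on one ketone.

Step 6
Reactants: 11 hydroxy enone
Product: 12 triethylsilyl ether of 11
Conditions: TESOTf, 2,6-lutidine, CH2Cl2, −78 → 0 °C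
Reagents that add atoms: triethylsilyl triflate CC[Si](CC)(CC)OS(=O)(=O)C(F)(F)F
Why: Silyl triflate with a hindered pyridine base silylates the tertiary alcohol at low temperature, which blocks retro-aldol opening and oxa-Michael addition in the later base-mediated step.

Step 7
Reactants: 12 silyl ether
Product: 14 2-{2-[(E)-but-2-enoyl]-3-isopropyl-1-methyl-3-[(triethylsilyl)oxy]cyclopentyl}acetaldehyde (acyl β; CH2CHO α; OSiEt3 β; iPr α), via secondary ozonide 13 (not isolated)
Conditions: O3, CH2Cl2, −78 °C, Sudan Red 7B end point; then PPh3, −78 °C → rt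
Reagents that add atoms: ozone [O-][O+]=O
Why: Ozonolysis (Criegee mechanism) with a dye end point should cleave the isolated monosubstituted alkene in preference to the electron-poor conjugated enone because ozone is electrophilic, and phosphine reduction of the ozonide releases the aldehyde.

Step 8
Reactants: 14 keto aldehyde
Product: 15 trans-fused 4β-[(triethylsilyl)oxy]daucane-6,9-dione (C8 epimers expected; the 8β-methyl epimer is drawn)
Conditions: 2-(pentafluorophenyl)-6,7-dihydro-5H-pyrrolo[2,1-c][1,2,4]triazol-2-ium tetrafluoroborate (20 mol %), i-Pr2NEt (1 equiv), toluene (0.02 M), 40 → 70 °C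
Reagents that add atoms: none
Why: Proposed new method: addition of the triazolylidene to the C9 aldehyde and a 1,2-proton shift generate the enaminol (Breslow) nucleophile, whose C9 attacks C8, the β-carbon of the crotonyl unit, and collapse of the adduct expels the carbene to leave the C6/C9 diketone. The closest known reaction type is the intramolecular Stetter reaction of aliphatic aldehydes onto tethered Michael acceptors, which is established for five- and six-membered rings closed in the exo mode, whereas here the acceptor carbonyl lies inside the ring being formed. The seven-membered ring closes 7-endo-trig, and the trans-1,2 arrangement of the two arms (C5 acyl β, C1 CH2CHO α) lets C9 reach C8 and leads to the unstrained trans-fused hydroazulene. C8 is the only new stereocentre; it is not controlled, can equilibrate next to the C9 ketone, and is removed in step 9. The step needs 1,4-addition to win over benzoin and aldol pathways: cross-benzoin attack on the C6 ketone would give a strained trans-fused bicyclo[3.3.0]octane and is reversible, aldol closures through C5 or C10 would give four-membered rings, and dilution with a weak amine base holds back intermolecular condensation. The C4 silyl ether prevents retro-aldol cleavage and oxa-Michael addition of the tertiary oxygen.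

Step 9
Reactants: 15 diketone
Product: 16 4β-[(triethylsilyl)oxy]dauc-7-ene-6,9-dione
Conditions: IBX (2.5 equiv), DMSO, 65–75 °C
Reagents that add atoms: none
Why: IBX-mediated ketone dehydrogenation can introduce unsaturation only between C7 and C8 because C1 and C4 are quaternary, and this position is activated by both carbonyls, so the uncontrolled C8 centre is removed and the cyclic (Z) ene-dione results.

Step 10
Reactants: 16 silyl ene-dione
Product: 17 4β-hydroxydauc-7-ene-6,9-dione
Conditions: HF·pyridine, pyridine, THF, 0 °C → rt
Reagents that add atoms: none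
Why: Fluoride-driven Si–O cleavage under buffered acidic conditions frees the tertiary alcohol without the basic conditions that could trigger retro-aldol opening or oxa-Michael closure.

Step 11
Reactants: 17 hydroxy ene-dione
Product: 18 4β,6α-dihydroxydauc-7-en-9-one
Conditions: Me4NBH(OAc)3, MeCN/AcOH (1:1), −30 → −20 °C
Reagents that add atoms: none
Why: Evans–Saksena reduction, in which acetate exchange binds boron to the C4 alkoxide and hydride is delivered through a six-membered transition state to the β face of C6 (the face of C4–O), should give the 6α-alcohol (1,3-anti diol) and leave the C9 carbonyl, which has no directing hydroxyl, untouched.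

Step 12
Reactants: 19 vanillic acid
Product: 21 4-[(tert-butyldimethylsilyl)oxy]-3-methoxybenzoic acid, via silyl ester 20 (not isolated)
Conditions: TBSCl (2.3 equiv), imidazole, DMF, rt; then AcOH/THF/H2O (3:1:1), rt
Reagents that add atoms: tert-butyldimethylsilyl chloride CC(C)(C)[Si](C)(C)Cl
Why: Silylation of both acidic OH groups followed by selective hydrolysis of the far more labile silyl ester leaves the phenol masked as its TBS ether for the esterification.

Step 13
Reactants: 18 diol enone; 21 protected vanillic acid
Product: 22 4β-hydroxy-9-oxodauc-7-en-6α-yl 4-[(tert-butyldimethylsilyl)oxy]-3-methoxybenzoate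
Conditions: DCC, DMAP (1 equiv), CH2Cl2, 0 °C → rt
Reagents that add atoms: none
Why: Steglich esterification acylates the secondary allylic C6 hydroxyl, while the tertiary C4 hydroxyl is too hindered to react and needs no protection.

Step 14
Reactants: 22 keto ester
Product: 23 4β,9β-dihydroxydauc-7-en-6α-yl 4-[(tert-butyldimethylsilyl)oxy]-3-methoxybenzoate
Conditions: NaBH4, CeCl3·7H2O, MeOH, −78 °C
Reagents that add atoms: none
Why: Luche reduction gives cerium-activated 1,2-hydride addition to the enone, and hydride should enter the α face of C9, anti to the axial C1 methyl that screens the β face (the 6α-aroyloxy group being pseudo-equatorial), which sets the 9β-hydroxyl.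

Step 15
Reactants: 23 silyl-protected ester
Product: 24 4β,9β-dihydroxydauc-7-en-6α-yl 4-hydroxy-3-methoxybenzoate (CNP0189996.3)
Conditions: TBAF, AcOH (1:1), THF, 0 °C
Reagents that add atoms: none
Why: Fluoride cleaves the aryl silyl ether rapidly, and the acetic acid buffer keeps the medium non-basic so that the ester neither migrates nor cleaves and the allylic alcohol is untouched.

**Compound list**

1 | 3-ethoxycyclopent-2-en-1-one | CCOC1=CC(=O)CC1 | starting material
2 | allylmagnesium bromide | C=CC[Mg]Br | starting material
3 | bromomagnesium 1-allyl-3-ethoxycyclopent-2-en-1-olate | C=CCC1(O[Mg]Br)C=C(OCC)CC1 | intermediate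
4 | 3-allylcyclopent-2-en-1-one | C=CCC1=CC(=O)CC1 | intermediate
5 | dimethylaluminium (R)-3-allyl-3-methylcyclopent-1-en-1-olate | C1=C(O[Al](C)C)CC[C@]1(C)CC=C | intermediate
6 | (R)-[(3-allyl-3-methylcyclopent-1-en-1-yl)oxy]trimethylsilane | C1=C(O[Si](C)(C)C)CC[C@]1(C)CC=C | intermediate
7 | (E)-crotonaldehyde | C/C=C/C=O | starting material
8 | lithium (R)-3-allyl-3-methylcyclopent-1-en-1-olate | C1=C(O[Li])CC[C@]1(C)CC=C | intermediate
9 | (2S,3R)-3-allyl-2-[(E)-1-hydroxybut-2-en-1-yl]-3-methylcyclopentan-1-one, C6 carbinol epimers | C/C=C/C(O)[C@H]1C(=O)CC[C@]1(C)CC=C | intermediate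
10 | 3-allyl-2-[(E)-1-hydroxybut-2-en-1-yl]-1-isopropyl-3-methylcyclopentan-1-ol (4β-OH, 4α-iPr, C5 chain β, allyl α), C6 epimers | C/C=C/C(O)[C@H]1[C@](O)(C(C)C)CC[C@]1(C)CC=C | intermediate
11 | (E)-1-[5-allyl-2-hydroxy-2-isopropyl-5-methylcyclopentyl]but-2-en-1-one (acyl β, OH β, iPr α, allyl α) | C/C=C/C(=O)[C@H]1[C@](O)(C(C)C)CC[C@]1(C)CC=C | intermediate
12 | triethylsilyl ether of 11 | C/C=C/C(=O)[C@H]1[C@](O[Si](CC)(CC)CC)(C(C)C)CC[C@]1(C)CC=C | intermediate
13 | secondary ozonide (1,2,4-trioxolane) of the allyl group of 12 | C/C=C/C(=O)[C@H]1[C@](O[Si](CC)(CC)CC)(C(C)C)CC[C@]1(C)CC2OCOO2 | intermediate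
14 | 2-{2-[(E)-but-2-enoyl]-3-isopropyl-1-methyl-3-[(triethylsilyl)oxy]cyclopentyl}acetaldehyde (acyl β, CH2CHO α, OSiEt3 β, iPr α) | C/C=C/C(=O)[C@H]1[C@](O[Si](CC)(CC)CC)(C(C)C)CC[C@]1(C)CC=O | intermediate
15 | trans-fused 4β-[(triethylsilyl)oxy]daucane-6,9-dione (C8 epimers; 8β-methyl drawn) | O=C2C[C@H](C)C(=O)C[C@@]3(C)CC[C@@](O[Si](CC)(CC)CC)(C(C)C)[C@H]23 | intermediate
16 | 4β-[(triethylsilyl)oxy]dauc-7-ene-6,9-dione | O=C2C=C(C)C(=O)C[C@@]3(C)CC[C@@](O[Si](CC)(CC)CC)(C(C)C)[C@H]23 | intermediate
17 | 4β-hydroxydauc-7-ene-6,9-dione | O=C2C=C(C)C(=O)C[C@@]3(C)CC[C@@](O)(C(C)C)[C@H]23 | intermediate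
18 | 4β,6α-dihydroxydauc-7-en-9-one | O[C@H]2C=C(C)C(=O)C[C@@]3(C)CC[C@@](O)(C(C)C)[C@H]23 | intermediate
19 | vanillic acid | COc1cc(C(=O)O)ccc1O | starting material
20 | tert-butyldimethylsilyl 4-[(tert-butyldimethylsilyl)oxy]-3-methoxybenzoate | COc1cc(C(=O)O[Si](C)(C)C(C)(C)C)ccc1O[Si](C)(C)C(C)(C)C | intermediate
21 | 4-[(tert-butyldimethylsilyl)oxy]-3-methoxybenzoic acid | COc1cc(C(=O)O)ccc1O[Si](C)(C)C(C)(C)C | intermediate
22 | 4β-hydroxy-9-oxodauc-7-en-6α-yl 4-[(tert-butyldimethylsilyl)oxy]-3-methoxybenzoate | COc1cc(C(=O)O[C@H]2C=C(C)C(=O)C[C@@]3(C)CC[C@@](O)(C(C)C)[C@H]23)ccc1O[Si](C)(C)C(C)(C)C | intermediate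
23 | 4β,9β-dihydroxydauc-7-en-6α-yl 4-[(tert-butyldimethylsilyl)oxy]-3-methoxybenzoate | COc1cc(C(=O)O[C@H]2C=C(C)[C@H](O)C[C@@]3(C)CC[C@@](O)(C(C)C)[C@H]23)ccc1O[Si](C)(C)C(C)(C)C | intermediate
24 | 4β,9β-dihydroxydauc-7-en-6α-yl 4-hydroxy-3-methoxybenzoate (CNP0189996.3) | COc1cc(C(=O)O[C@H]2C=C(C)[C@H](O)C[C@@]3(C)CC[C@@](O)(C(C)C)[C@H]23)ccc1O | target

**Step count**

Total: 15 steps. Longest linear sequence: 14 steps (steps 1–11 and 13–15); step 12 is a one-step side branch.

**Steps most likely to fail**

Step 8 (bears the label "Proposed new method:"). The 7-endo addition of the enaminol to the β-methyl enone may be slower than the exo closures on which the method is proven, so that the aldehyde is consumed by intermolecular benzoin or aldol condensation, or the carbene is lost by addition to the enone. The fallback uses known chemistry, a 7-endo-trig acyl radical cyclisation, and sets out from 14. Pinnick oxidation (NaClO2, NaH2PO4, 2-methyl-2-butene, t-BuOH/H2O) should give the carboxylic acid F1. Diphenyl diselenide and tributylphosphine should convert it into the Se-phenyl selenoester F2. Bu3SnH and AIBN in refluxing benzene under syringe-pump dilution should then generate the nucleophilic acyl radical, which adds to C8 (polarity-matched, giving the α-keto radical at C7) rather than to C7. Hydrogen transfer should give the diketone, and the route is rejoined at 15.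

Step 11. Acetate/alkoxide exchange at the hindered tertiary C4 hydroxyl may be slow, so that undirected or conjugate hydride transfer to the ene-dione competes, or the free hydroxyl adds to C7. The fallback changes the order of events so that the directed reduction is run before the double bond exists, and sets out from 15. HF·pyridine should give the hydroxy diketone F3. Me4NBH(OAc)3 should then reduce only the β-hydroxy ketone to the 6α-alcohol F4, the isolated C9 ketone being inert. DCC/DMAP with 21 should give the saturated keto ester F5. IBX dehydrogenation of the C9 ketone, which can only desaturate C8–C7, should then give the enone, and the route is rejoined at 22.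

Step 14. Facial selectivity in the hydride addition to C9 may be poor or reversed (β-face attack, giving the 9α-alcohol). The fallback inverts the carbinol centre instead of relying on substrate bias, and sets out from 22. The reduction is taken to the 9α-alcohol F6. Mitsunobu reaction (p-nitrobenzoic acid, PPh3, DIAD) should give the inverted 9β p-nitrobenzoate F7. K2CO3 in MeOH at 0 °C should then cleave the electron-poor p-nitrobenzoate and the aryl silyl ether while the electron-rich vanillate survives, and the route is rejoined at 24.

**Further compounds**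

F1 | step 8 | 2-{2-[(E)-but-2-enoyl]-3-isopropyl-1-methyl-3-[(triethylsilyl)oxy]cyclopentyl}acetic acid | C/C=C/C(=O)[C@H]1[C@](O[Si](CC)(CC)CC)(C(C)C)CC[C@]1(C)CC(=O)O
F2 | step 8 | Se-phenyl selenoester of F1 | C/C=C/C(=O)[C@H]1[C@](O[Si](CC)(CC)CC)(C(C)C)CC[C@]1(C)CC(=O)[Se]c1ccccc1
F3 | step 11 | 4β-hydroxydaucane-6,9-dione (C8 epimers; 8β-methyl drawn) | O=C2C[C@H](C)C(=O)C[C@@]3(C)CC[C@@](O)(C(C)C)[C@H]23
F4 | step 11 | 4β,6α-dihydroxydaucan-9-one (C8 epimers; 8β-methyl drawn) | O[C@H]2C[C@H](C)C(=O)C[C@@]3(C)CC[C@@](O)(C(C)C)[C@H]23
F5 | step 11 | 4β-hydroxy-9-oxodaucan-6α-yl 4-[(tert-butyldimethylsilyl)oxy]-3-methoxybenzoate (C8 epimers; 8β-methyl drawn) | COc1cc(C(=O)O[C@H]2C[C@H](C)C(=O)C[C@@]3(C)CC[C@@](O)(C(C)C)[C@H]23)ccc1O[Si](C)(C)C(C)(C)C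
F6 | step 14 | 4β,9α-dihydroxydauc-7-en-6α-yl 4-[(tert-butyldimethylsilyl)oxy]-3-methoxybenzoate | COc1cc(C(=O)O[C@H]2C=C(C)[C@@H](O)C[C@@]3(C)CC[C@@](O)(C(C)C)[C@H]23)ccc1O[Si](C)(C)C(C)(C)C
F7 | step 14 | 4β-hydroxy-9β-(4-nitrobenzoyloxy)dauc-7-en-6α-yl 4-[(tert-butyldimethylsilyl)oxy]-3-methoxybenzoate | COc1cc(C(=O)O[C@H]2C=C(C)[C@H](OC(=O)c4ccc(cc4)[N+](=O)[O-])C[C@@]3(C)CC[C@@](O)(C(C)C)[C@H]23)ccc1O[Si](C)(C)C(C)(C)C
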